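The numbers are made up; no experiment stands behind them.

The neighbouring reading of this flask at 25 h is where I will try my rule at the end; first comes the reading at 6.0 h.

substrate 0.020 M; time 6.0 h

    substrate ⇌ target (K1 = 9.5, k1 = 0.0046 s⁻¹)
    substrate ⇌ isomer of the product A (K2 = 3.0, k2 = 0.0025 s⁻¹)
    2 substrate → self-condensation product (k3 = 0.0021 M⁻¹ s⁻¹)
    target ⇌ isomer of the product B (K4 = 18, k4 = 1.5 × 10⁻⁵ s⁻¹)

- percentages count the substrate that a species holds: one self-condensation product counts as two
- a doubled species enters its step squared and goes two at a time
- the reaction counts as stopped when no species that holds the substrate changes by six tenths of a point or more over the second half of the time
- run time (flask): 6.0 h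

* the state of affairs at 6.0 h: stopped, and by what, or still going (forward and back rates have come level / all of the substrate has reacted / it is still moving)
* share of the substrate used up at 6.0 h
* target at 6.0 h, in percent of the substrate charged
* isomer of the product B at 6.0 h, in percent of the substrate charged
* isomer of the product A at 6.0 h, in percent of the substrate charged

At the bench I treat this as a pre-equilibrium with a slow drain. Substrate exchanges with target and with isomer of the product A at relaxation half-lives of 2.27 min and 3.47 min, each reckoned for its own step alone and both shorter than the run of 6.0 h. So I call these three the pool and set forward and back rates level. With one rate divided by the other, time drops out, and substrate, target and isomer of the product A stand as 1 : 9.5 : 3.0. That gives 70.4%, which I name target's share of the pool. I leave self-condensation out, its opening rate being 0.0183 of the forward rate into target.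

With self-condensation left out, the pool loses material through target into isomer of the product B, so it drains at the rate constant of that step times the share, 0.0380 h⁻¹; that step, with a rate constant far below the one from substrate into target, is the rate-limiting step of this loss. By this reckoning the pool keeps 79.6% after 6.0 h. I commit to target 56.0%, isomer of the product A 17.7%, isomer of the product B 20.4%, conversion 94.1%, and the state: it is still moving.

The rule has a border, since it runs the drain one way. Back rate over forward rate in that step is isomer of the product B over its equilibrium constant times target: reckoned 0.0202 at 6.0 h, but 0.125 at 25 h, so by then I expect the rule to read target low.

The forecast says it is still moving, with conversion 94.2%, target 55.6%, isomer of the product B 19.8% and isomer of the product A 17.5%: “The slow leak from target to isomer B has a timescale of about a day”. On target my figure differs from it by 0.42 percentage points.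

The simulation gives it is still moving, with conversion 94.1%, target 55.3%, isomer of the product B 19.6% and isomer of the product A 17.8%. Over the second half of this flask's time the largest change is 9.4 points. Target's part of the three pool readings at 6.00 h is 70.0%, against the carried 70.4%. For the neighbouring flask read at 25 h, the share times what the drain leaves gives target 27.2%, and in that flask target stands at 27.7%.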